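**Plan**

Ring numbering used throughout: C1(=O), C2(OMe), C3(Me), C4(=O), C5(H), C6(side chain).

1. Retrosynthesis: the quinone goes back to the cyclohexa-2,5-diene-1,4-diol (C1, C4 as carbinols). Then the ring bond C5=C6 and the exocyclic =CH2 are cut together (retro ring-closing enyne metathesis) to an open-chain 1-en-7-yne diol.
2. Enabling feature: ring C6=C5(H) is conjugated with the exocyclic C=CH2. This 2-substituted buta-1,3-diene, half in the ring and half in the chain, is what exo enyne metathesis of a vinyl group and an alkyne leaves behind. C1 and C4 carry oxygen, so the ring can be closed at the diol level.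
3. The C2=C3 enol ether must hold C1 and C4 cis. This is secured by a temporary C1–C4 bond, the fourth side of a squarate-derived cyclobutene (not in the target), which is cut by glycol cleavage before the ring closure.
4. Forward: (S)-alkynol (4 steps); dimethyl squarate to 3-methoxy-4-methylcyclobutenedione; alkynyl then vinyl 1,2-additions fix the ring regiochemistry; tiglate on; four-ring opened and reduced; the only ring of the target is closed in step 10; oxidation gives the quinone.
5. Stereochemistry: the single (S) centre comes from a catalyst-controlled transfer hydrogenation of an ynone (step 3) and is never touched again.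

Key step: step 10

Remark: the cyclobutene, open-chain and cyclohexadiene intermediates carry transient, uncontrolled carbinol centres and are carried as diastereomer mixtures; all of these centres are sp2 in the target.

**Route**

Step 1
Reactants: 1 4-methylpent-3-enoic acid
Product: 2 N-methoxy-N,4-dimethylpent-3-enamide
Conditions: CDI, CH2Cl2, 0 °C to rt; then MeNH(OMe)·HCl, rt
Reagents that add atoms: N,O-dimethylhydroxylamine hydrochloride, CNOC.Cl
Why: Acyl imidazolide formation and aminolysis (Weinreb amide synthesis) run under near-neutral conditions that should keep the β,γ-double bond out of conjugation.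

Step 2
Reactants: 2 N-methoxy-N,4-dimethylpent-3-enamide; 3 ethynyltrimethylsilane
Product: 4 6-methyl-1-(trimethylsilyl)hept-5-en-1-yn-3-one
Conditions: 3, n-BuLi, THF, −78 °C; then 2, −78 to −20 °C; cold sat. aq. NH4Cl
Reagents that add atoms: none
Why: Lithium trimethylsilylacetylide adds once to the Weinreb amide and the chelated tetrahedral adduct holds until cold work-up (Weinreb ketone synthesis), which should prevent over-addition and migration of the alkene into conjugation.

Step 3
Reactants: 4 6-methyl-1-(trimethylsilyl)hept-5-en-1-yn-3-one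
Product: 5 (3S)-6-methyl-1-(trimethylsilyl)hept-5-en-1-yn-3-ol
Conditions: Ru[(S,S)-TsNCH(Ph)CH(Ph)NH](p-cymene) (1 mol %), i-PrOH, rt
Reagents that add atoms: none
Why: Noyori asymmetric transfer hydrogenation of an alkynyl ketone, in which the (S,S)-ligand ruthenium hydride delivers hydrogen to one carbonyl face with the alkyne in the place usually taken by an aryl group, should set the (S)-carbinol under catalyst control without reducing the isolated alkene or the silylalkyne.

Step 4
Reactants: 5 (3S)-6-methyl-1-(trimethylsilyl)hept-5-en-1-yn-3-ol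
Product: 6 (3S)-6-methylhept-5-en-1-yn-3-ol
Conditions: K2CO3 (cat.), MeOH, rt
Reagents that add atoms: none
Why: Base-catalysed methanolysis of the C(sp)–Si bond frees the terminal alkyne and does not touch the carbinol centre.

Step 5
Reactants: 7 dimethyl squarate (3,4-dimethoxycyclobut-3-ene-1,2-dione)
Product: 9 3-methoxy-4-methylcyclobut-3-ene-1,2-dione, via methyllithium adduct 8 (not isolated)
Conditions: MeLi, THF, −78 °C; then (CF3CO)2O, −78 °C; aq. NaHCO3 work-up
Reagents that add atoms: methyllithium, [Li]C
Why: 1,2-Addition of methyllithium to one squarate carbonyl, trifluoroacetylation of the adduct and ionisation assisted by the vinylogous methoxy group with loss of methanol on work-up is the standard route to 3-alkoxy-4-alkylcyclobutenediones.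

Step 6
Reactants: 6 (3S)-6-methylhept-5-en-1-yn-3-ol; 9 3-methoxy-4-methylcyclobut-3-ene-1,2-dione
Product: 10 4-hydroxy-4-[(3S)-3-hydroxy-6-methylhept-5-en-1-yn-1-yl]-3-methoxy-2-methylcyclobut-2-en-1-one
Conditions: 6, n-BuLi (2.05 equiv), THF, −78 °C; then 9, −78 °C; sat. aq. NH4Cl at −78 °C; work-up below rt
Reagents that add atoms: none
Why: The acetylide end of the dianion adds 1,2 to the more electrophilic carbonyl of 9, the one next to the methoxy-bearing carbon and outside the vinylogous ester (established regiochemistry for 3-alkoxy-4-alkylcyclobutenediones), which puts the alkyne on the future C1; the product is kept cold to avoid thermal ring opening (Moore rearrangement).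

Step 7
Reactants: 10 4-hydroxy-4-[(3S)-3-hydroxy-6-methylhept-5-en-1-yn-1-yl]-3-methoxy-2-methylcyclobut-2-en-1-one
Product: 11 1-ethenyl-2-[(3S)-3-hydroxy-6-methylhept-5-en-1-yn-1-yl]-3-methoxy-4-methylcyclobut-3-ene-1,2-diol
Conditions: CH2=CHMgBr (3.5 equiv), CeCl3, THF, −78 °C; sat. aq. NH4Cl at −78 °C
Reagents that add atoms: vinylmagnesium bromide, C=C[Mg]Br
Why: After deprotonating both hydroxyls the vinyl cerium/magnesium reagent adds 1,2 to the strained ring ketone (as in sequential double additions to squarate esters) and puts the vinyl group on the future C4; the cold quench is meant to forestall oxyanion-accelerated ring opening, and the cis/trans ratio at the new carbinol is irrelevant.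

Step 8
Reactants: 11 1-ethenyl-2-[(3S)-3-hydroxy-6-methylhept-5-en-1-yn-1-yl]-3-methoxy-4-methylcyclobut-3-ene-1,2-diol; 12 tiglic acid ((2E)-2-methylbut-2-enoic acid)
Product: 13 (3S)-1-(2-ethenyl-1,2-dihydroxy-4-methoxy-3-methylcyclobut-3-en-1-yl)-6-methylhept-5-en-1-yn-3-yl (2E)-2-methylbut-2-enoate
Conditions: DCC, DMAP (cat.), CH2Cl2, 0 °C
Reagents that add atoms: none
Why: Steglich esterification should acylate only the secondary propargylic hydroxyl, since both ring hydroxyls are tertiary, and its neutral conditions spare the acid-labile tertiary allylic carbinol next to the enol ether.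

Step 9
Reactants: 13 (3S)-1-(2-ethenyl-1,2-dihydroxy-4-methoxy-3-methylcyclobut-3-en-1-yl)-6-methylhept-5-en-1-yn-3-yl (2E)-2-methylbut-2-enoate
Product: 15 (4E,9S)-3,6-dihydroxy-5-methoxy-4,12-dimethyltrideca-1,4,11-trien-7-yn-9-yl (2E)-2-methylbut-2-enoate (the two carbinol carbons cis on the enol ether double bond), via cis-enedione 14 (not isolated)
Conditions: Pb(OAc)4, K2CO3, CH2Cl2, −20 °C; filter through Celite; then CeCl3·7H2O, NaBH4, MeOH, −78 °C
Reagents that add atoms: none
Why: Criegee glycol cleavage of the strained di-tertiary diol (cis isomer fast, trans isomer helped by ring strain) gives an enedione whose acyl groups are cis because they were joined in the four-membered ring, and immediate Luche 1,2-reduction of both conjugated ketones, which leaves the tiglate alone, should remove the push–pull character before the double bond can isomerise.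

Step 10
Reactants: 15 (4E,9S)-3,6-dihydroxy-5-methoxy-4,12-dimethyltrideca-1,4,11-trien-7-yn-9-yl (2E)-2-methylbut-2-enoate
Product: 16 (3S)-2-(3,6-dihydroxy-5-methoxy-4-methylcyclohexa-1,4-dien-1-yl)-6-methylhepta-1,5-dien-3-yl (2E)-2-methylbut-2-enoate
Conditions: second-generation Grubbs catalyst RuCl2(=CHPh)(H2IMes)(PCy3) (5 mol %), degassed CH2Cl2 (5 mM), 40 °C; ethyl vinyl ether quench; filtration through Et3N-deactivated silica
Reagents that add atoms: none
Why: The ruthenium alkylidene loads onto the only monosubstituted alkene, adds across the alkyne with the carbene carbon bonding to the proximal alkyne carbon, and the ruthenacyclobutene opens to a vinyl carbene that takes up a methylidene from a second molecule of 15, so the ring C5=C6 bond and the exocyclic =CH2 arise in one isomerisation with no by-product. The closest known reaction type is exo ring-closing enyne metathesis of 1,7-enynes to 1-(alk-1-en-2-yl)cyclohexenes, including its use to build six-membered carbocycles that are afterwards aromatised. The six-membered ring closes in the exo mode with respect to the alkyne; the endo mode would give a seven-membered ring and is not expected. No stereocentre is created, the propargylic tiglate centre is untouched, and the two ring carbinol centres are mixtures that converge in step 11. The selectivity needed is site selectivity among four C=C bonds, and the substrate secures it: the prenyl and tiglate alkenes are trisubstituted (the latter also electron-poor), closure onto the prenyl group would need a four-membered ring, and the cis enol ether inherited from the cyclobutene holds the vinyl and alkynyl ends within reach.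

Step 11
Reactants: 16 (3S)-2-(3,6-dihydroxy-5-methoxy-4-methylcyclohexa-1,4-dien-1-yl)-6-methylhepta-1,5-dien-3-yl (2E)-2-methylbut-2-enoate
Product: 18 (3S)-2-(5-methoxy-4-methyl-3,6-dioxocyclohexa-1,4-dien-1-yl)-6-methylhepta-1,5-dien-3-yl (2E)-2-methylbut-2-enoate (the target), via hydroxy dienone 17 (not isolated)
Conditions: activated MnO2 (excess), CH2Cl2, rt
Reagents that add atoms: none
Why: MnO2 should oxidise the two doubly allylic ring carbinols in turn (allylic alcohol oxidation, first at C4 where the new carbonyl is vinylogous to the methoxy group) to the quinone, while the ester, the diene and the prenyl group carry no oxidisable hydroxyl.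

**Compound list**

1 | 4-methylpent-3-enoic acid | CC(C)=CCC(=O)O | starting material
2 | N-methoxy-N,4-dimethylpent-3-enamide | CC(C)=CCC(=O)N(C)OC | intermediate
3 | ethynyltrimethylsilane | C#C[Si](C)(C)C | starting material
4 | 6-methyl-1-(trimethylsilyl)hept-5-en-1-yn-3-one | CC(C)=CCC(=O)C#C[Si](C)(C)C | intermediate
5 | (3S)-6-methyl-1-(trimethylsilyl)hept-5-en-1-yn-3-ol | C[Si](C)(C)C#C[C@H](CC=C(C)C)O | intermediate
6 | (3S)-6-methylhept-5-en-1-yn-3-ol | C#C[C@H](CC=C(C)C)O | intermediate
7 | dimethyl squarate (3,4-dimethoxycyclobut-3-ene-1,2-dione) | COC1=C(OC)C(=O)C1=O | starting material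
8 | 4-hydroxy-2,3-dimethoxy-4-methylcyclobut-2-en-1-one (formed as its lithium alkoxide, then its trifluoroacetate) | COC1=C(OC)C(C)(O)C1=O | intermediate
9 | 3-methoxy-4-methylcyclobut-3-ene-1,2-dione | COC1=C(C)C(=O)C1=O | intermediate
10 | 4-hydroxy-4-[(3S)-3-hydroxy-6-methylhept-5-en-1-yn-1-yl]-3-methoxy-2-methylcyclobut-2-en-1-one | COC1=C(C)C(=O)C1(O)C#C[C@H](CC=C(C)C)O | intermediate
11 | 1-ethenyl-2-[(3S)-3-hydroxy-6-methylhept-5-en-1-yn-1-yl]-3-methoxy-4-methylcyclobut-3-ene-1,2-diol | C=CC1(O)C(C)=C(OC)C1(O)C#C[C@H](CC=C(C)C)O | intermediate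
12 | tiglic acid ((2E)-2-methylbut-2-enoic acid) | C/C=C(\C)C(=O)O | starting material
13 | (3S)-1-(2-ethenyl-1,2-dihydroxy-4-methoxy-3-methylcyclobut-3-en-1-yl)-6-methylhept-5-en-1-yn-3-yl (2E)-2-methylbut-2-enoate | C=CC1(O)C(C)=C(OC)C1(O)C#C[C@H](CC=C(C)C)OC(=O)/C(C)=C/C | intermediate
14 | (4E,9S)-5-methoxy-4,12-dimethyl-3,6-dioxotrideca-1,4,11-trien-7-yn-9-yl (2E)-2-methylbut-2-enoate (acyl groups cis) | C=CC(=O)/C(C)=C(/OC)C(=O)C#C[C@H](CC=C(C)C)OC(=O)/C(C)=C/C | intermediate
15 | (4E,9S)-3,6-dihydroxy-5-methoxy-4,12-dimethyltrideca-1,4,11-trien-7-yn-9-yl (2E)-2-methylbut-2-enoate | C=CC(O)/C(C)=C(/OC)C(O)C#C[C@H](CC=C(C)C)OC(=O)/C(C)=C/C | intermediate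
16 | (3S)-2-(3,6-dihydroxy-5-methoxy-4-methylcyclohexa-1,4-dien-1-yl)-6-methylhepta-1,5-dien-3-yl (2E)-2-methylbut-2-enoate | C=C(C1=CC(O)C(C)=C(OC)C1O)[C@H](CC=C(C)C)OC(=O)/C(C)=C/C | intermediate
17 | (3S)-2-(6-hydroxy-5-methoxy-4-methyl-3-oxocyclohexa-1,4-dien-1-yl)-6-methylhepta-1,5-dien-3-yl (2E)-2-methylbut-2-enoate | C=C(C1=CC(=O)C(C)=C(OC)C1O)[C@H](CC=C(C)C)OC(=O)/C(C)=C/C | intermediate
18 | (3S)-2-(5-methoxy-4-methyl-3,6-dioxocyclohexa-1,4-dien-1-yl)-6-methylhepta-1,5-dien-3-yl (2E)-2-methylbut-2-enoate | C=C(C1=CC(=O)C(C)=C(OC)C1=O)[C@H](CC=C(C)C)OC(=O)/C(C)=C/C | target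

**Step count and risks**

Total steps: 11. Longest linear sequence: 10 (steps 1–4 and 6–11; step 5 is a one-step branch).

Three steps most likely to fail:

1. Step 7. After the vinyl reagent has added, the dialkoxide of the 1-vinyl-2-alkynylcyclobutenediol may undergo oxyanion-accelerated conrotatory ring opening or oxy-Cope rearrangement before it is quenched. The organometallic may also attack the methoxy-bearing carbon by addition–elimination. Fallback, setting out from 10 and returning at 15: the vinyl group is brought in only after the four-membered ring has been opened, so no carbanion meets the cyclobutene. Steglich esterification of the secondary hydroxyl of 10 with 12 gives the hydroxycyclobutenone tiglate F1. Luche reduction of its ring ketone (NaBH4, CeCl3·7H2O, MeOH, −78 °C) gives the cyclobutene-1,4-diol F2. Criegee cleavage (Pb(OAc)4, K2CO3) gives the cis keto aldehyde F3. Nozaki–Hiyama–Kishi vinylation (vinyl bromide, CrCl2, NiCl2 cat., DMF), selective for the aldehyde over the ynone and the ester, gives the hydroxy ynone F4, which may rest partly as its five-membered lactol. Luche reduction of F4 gives 15. This path also bypasses steps 8 and 9.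

2. Step 10. Turnover may stall because the internal alkyne lies between two oxygenated carbons and the free hydroxyls can bind ruthenium. A ruthenium hydride may isomerise the vinyl carbinol to an ethyl ketone, and the product may lose water during the run. Fallback, setting out from 15 and returning at 16: the catalyst is given a hydroxyl-free substrate. TESCl/imidazole converts 15 to the bis(triethylsilyl) ether F5. Ring-closing enyne metathesis of F5 (routine for silyl-protected enynols) gives the silylated cyclohexadiene F6, which cannot dehydrate. TBAF buffered with AcOH at 0 °C releases 16 just before the oxidation.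

3. Step 11. The C4 hydroxyl of 16 (vinylogous to the methoxy group) may ionise on the MnO2 surface or on silica and the C1 hydrogen be lost, so the ring aromatises by dehydration instead of being oxidised. Fallback, setting out from 16 and returning at 18: the dehydration is made the intended path. PPTS (cat.) in CH2Cl2 converts 16 to the phenol F7, with its hydroxyl at the former C1 and the para position free. Teuber oxidation with ON(SO3K)2 (Fremy's salt, KH2PO4 buffer, acetone/H2O) then gives 18.

Further compounds
F1 | step 7 | (3S)-1-(1-hydroxy-2-methoxy-3-methyl-4-oxocyclobut-2-en-1-yl)-6-methylhept-5-en-1-yn-3-yl (2E)-2-methylbut-2-enoate | COC1=C(C)C(=O)C1(O)C#C[C@H](CC=C(C)C)OC(=O)/C(C)=C/C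
F2 | step 7 | (3S)-1-(1,4-dihydroxy-2-methoxy-3-methylcyclobut-2-en-1-yl)-6-methylhept-5-en-1-yn-3-yl (2E)-2-methylbut-2-enoate | COC1=C(C)C(O)C1(O)C#C[C@H](CC=C(C)C)OC(=O)/C(C)=C/C
F3 | step 7 | (2E,7S)-3-methoxy-2,10-dimethyl-1,4-dioxoundeca-2,9-dien-5-yn-7-yl (2E)-2-methylbut-2-enoate | O=C/C(C)=C(/OC)C(=O)C#C[C@H](CC=C(C)C)OC(=O)/C(C)=C/C
F4 | step 7 | (4E,9S)-3-hydroxy-5-methoxy-4,12-dimethyl-6-oxotrideca-1,4,11-trien-7-yn-9-yl (2E)-2-methylbut-2-enoate | C=CC(O)/C(C)=C(/OC)C(=O)C#C[C@H](CC=C(C)C)OC(=O)/C(C)=C/C
F5 | step 10 | (4E,9S)-5-methoxy-4,12-dimethyl-3,6-bis(triethylsilyloxy)trideca-1,4,11-trien-7-yn-9-yl (2E)-2-methylbut-2-enoate | C=CC(O[Si](CC)(CC)CC)/C(C)=C(/OC)C(O[Si](CC)(CC)CC)C#C[C@H](CC=C(C)C)OC(=O)/C(C)=C/C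
F6 | step 10 | (3S)-2-[5-methoxy-4-methyl-3,6-bis(triethylsilyloxy)cyclohexa-1,4-dien-1-yl]-6-methylhepta-1,5-dien-3-yl (2E)-2-methylbut-2-enoate | C=C(C1=CC(O[Si](CC)(CC)CC)C(C)=C(OC)C1O[Si](CC)(CC)CC)[C@H](CC=C(C)C)OC(=O)/C(C)=C/C
F7 | step 11 | (3S)-2-(2-hydroxy-3-methoxy-4-methylphenyl)-6-methylhepta-1,5-dien-3-yl (2E)-2-methylbut-2-enoate | C=C(c1ccc(C)c(OC)c1O)[C@H](CC=C(C)C)OC(=O)/C(C)=C/C
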